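The seven-membered ring is cut at both bonds of its carbonyl carbon, C1–C2 and C1–C7. This works because C1 lies between two CH2-level ring carbons: C2, which is allylic once the ring alkene is placed at C3=C4, and the C7 methylene next to the aryl-bearing C6. Tosylmethyl isocyanide then acts as a one-carbon carbonyl dianion equivalent: in a single operation it is alkylated twice by an open-chain (Z)-dienyl dibromide that already carries the styryl group and the threo C5/C6 diaryl unit, the cycloheptene ring closes, and acid releases the C1 ketone. Moving the alkene into conjugation and cleaving the methyl ethers complete the synthesis.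

Key step: step 9

Remark on the chemistry: ring numbering C1 (carbonyl), C2, C3 (styryl), C4, C5 (3,5-dioxygenated aryl), C6 (3,4-dioxygenated aryl), C7 is used for every intermediate; both leaving groups of the cyclisation precursor are bromides installed together from a diol (iodide at C7 is generated in the flask by NaI), because a C7 halide carried through the nitronate and aldehyde stages would be displaced intramolecularly.

Step 1
Reactants: 1 (3,4-dimethoxyphenyl)acetaldehyde; 2 (E)-1,3-dimethoxy-5-(2-nitroethenyl)benzene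
Product: 4 (2S,3S)-2-(3,4-dimethoxyphenyl)-3-(3,5-dimethoxyphenyl)-4-nitrobutan-1-ol, via nitro aldehyde 3 (not isolated)
Conditions: (S)-α,α-diphenylprolinol trimethylsilyl ether (10 mol %), 4-nitrophenol (10 mol %), toluene, 0 °C; then MeOH, NaBH4, 0 °C
Reagents that add atoms: none
Why: Enamine-catalysed asymmetric Michael addition of an aldehyde to a nitroalkene, in which the (E)-enamine of 1, shielded on one face by the diaryl(silyloxy)methyl group, attacks the nitroalkene through a synclinal transition state and so should set C6 (S) and C5 (S) together as the syn (threo) pair, while NaBH4 added to the same flask reduces the configurationally labile α-aryl aldehyde before C6 can epimerise.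

Step 2
Reactants: 4 (2S,3S)-2-(3,4-dimethoxyphenyl)-3-(3,5-dimethoxyphenyl)-4-nitrobutan-1-ol
Product: 5 (2S,3S)-2-(3,4-dimethoxyphenyl)-3-(3,5-dimethoxyphenyl)-4-nitrobutyl 2,2-dimethylpropanoate
Conditions: PivCl, pyridine, DMAP (cat.), CH2Cl2, 0 °C to rt
Reagents that add atoms: pivaloyl chloride, CC(C)(C)C(Cl)=O
Why: Acylation of a primary alcohol, chosen because the pivalate prevents lactol formation and oxa-Michael addition in the next steps, survives brief methoxide treatment, and is later removed by the same hydride that reduces the ester.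

Step 3
Reactants: 5 (2S,3S)-2-(3,4-dimethoxyphenyl)-3-(3,5-dimethoxyphenyl)-4-nitrobutyl 2,2-dimethylpropanoate
Product: 6 (2S,3S)-2-(3,4-dimethoxyphenyl)-3-(3,5-dimethoxyphenyl)-4-oxobutyl 2,2-dimethylpropanoate
Conditions: NaOMe, MeOH, 0 °C; then aq. TiCl3, NH4OAc (pH ca. 5), THF, rt; used crude
Reagents that add atoms: water, O
Why: Nef reaction in its reductive titanium trichloride variant, in which the nitronate is reduced by trivalent titanium to the N-unsubstituted imine that hydrolyses at pH 5 to the C4 aldehyde without cleaving the pivalate or enolising the α-aryl centre C5.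

Step 4
Reactants: 7 methyl 2-[bis(2,2,2-trifluoroethoxy)phosphoryl]acetate
Product: 9 methyl 2-[bis(2,2,2-trifluoroethoxy)phosphoryl]-2-bromoacetate, via dibromophosphonate 8 (not isolated)
Conditions: Br2, aq. NaOH, 0 °C; then SnCl2·2H2O, EtOH/H2O, 0 °C
Reagents that add atoms: bromine, BrBr
Why: α-Halogenation of an active methylene followed by selective reductive monodebromination, in which hypobromite brominates the doubly activated CH2 twice and divalent tin removes one bromine, the established two-stage access to α-monobromo phosphonoacetates free of unbrominated phosphonate.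

Step 5
Reactants: 6 (2S,3S)-2-(3,4-dimethoxyphenyl)-3-(3,5-dimethoxyphenyl)-4-oxobutyl 2,2-dimethylpropanoate; 9 methyl 2-[bis(2,2,2-trifluoroethoxy)phosphoryl]-2-bromoacetate
Product: 10 methyl (2E,4R,5S)-2-bromo-5-(3,4-dimethoxyphenyl)-4-(3,5-dimethoxyphenyl)-6-[(2,2-dimethylpropanoyl)oxy]hex-2-enoate
Conditions: t-BuOK, 18-crown-6, THF, −78 °C
Reagents that add atoms: none
Why: Horner–Wadsworth–Emmons olefination of the Still–Gennari type, in which the electron-poor bis(trifluoroethyl) phosphonate makes elimination from the first-formed adduct fast and irreversible and so should place the ester (the future C2) cis to C5 (the E descriptor arises only because bromine outranks the ester), while the preformed, weakly basic phosphonate anion at −78 °C should not enolise the aldehyde.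

Step 6
Reactants: 10 methyl (2E,4R,5S)-2-bromo-5-(3,4-dimethoxyphenyl)-4-(3,5-dimethoxyphenyl)-6-[(2,2-dimethylpropanoyl)oxy]hex-2-enoate
Product: 11 (2E,4R,5S)-2-bromo-5-(3,4-dimethoxyphenyl)-4-(3,5-dimethoxyphenyl)hex-2-ene-1,6-diol
Conditions: i-Bu2AlH (6 equiv), CH2Cl2, −78 to 0 °C; aq. potassium sodium tartrate
Reagents that add atoms: none
Why: Hydride reduction with excess i-Bu2AlH, which takes the conjugated ester to the allylic alcohol by 1,2-reduction and cleaves the pivalate in the same operation, leaving the vinyl bromide and the alkene geometry untouched and removing the ester that made C5–H acidic.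

Step 7
Reactants: 11 (2E,4R,5S)-2-bromo-5-(3,4-dimethoxyphenyl)-4-(3,5-dimethoxyphenyl)hex-2-ene-1,6-diol; 12 [(E)-2-phenylethenyl]boronic acid
Product: 13 (2Z,4S,5S)-5-(3,4-dimethoxyphenyl)-4-(3,5-dimethoxyphenyl)-2-[(E)-2-phenylethenyl]hex-2-ene-1,6-diol
Conditions: Pd(PPh3)4 (5 mol %), K2CO3, DME/H2O, 70 °C
Reagents that add atoms: none
Why: Suzuki–Miyaura coupling, in which oxidative addition of zerovalent palladium into the unhindered vinyl bromide, transmetallation and reductive elimination all proceed with retention, so the styryl group should take the place of bromine trans to C5 and leave the hydroxymethyl group (C2) cis to C5.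

Step 8
Reactants: 13 (2Z,4S,5S)-5-(3,4-dimethoxyphenyl)-4-(3,5-dimethoxyphenyl)-2-[(E)-2-phenylethenyl]hex-2-ene-1,6-diol
Product: 14 [(1E,3Z,5S,6S)-7-bromo-3-(bromomethyl)-6-(3,4-dimethoxyphenyl)-5-(3,5-dimethoxyphenyl)hepta-1,3-dien-1-yl]benzene
Conditions: CBr4, PPh3, CH2Cl2, 0 °C; used at once
Reagents that add atoms: carbon tetrabromide, BrC(Br)(Br)Br
Why: Appel reaction, in which both primary alcohols are converted through their alkoxyphosphonium salts into bromides by SN2 under neutral conditions that spare the diene geometry, the electron-rich arenes and both stereocentres.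

Step 9
Reactants: 14 [(1E,3Z,5S,6S)-7-bromo-3-(bromomethyl)-6-(3,4-dimethoxyphenyl)-5-(3,5-dimethoxyphenyl)hepta-1,3-dien-1-yl]benzene; 15 tosylmethyl isocyanide
Product: 17 (5S,6S)-6-(3,4-dimethoxyphenyl)-5-(3,5-dimethoxyphenyl)-3-[(E)-2-phenylethenyl]cyclohept-3-en-1-one, via cyclic tosyl isocyanide 16 (not isolated)
Conditions: NaH (2.2 equiv), NaI (0.2 equiv), DMSO/Et2O, rt, slow addition of 14 and 15 (final ca. 0.01 M); then conc. aq. HCl, Et2O/CH2Cl2, 0 °C
Reagents that add atoms: water, O
Why: The sodium salt of 15 (pKa ca. 14) displaces the allylic bromide at C2 by SN2, the monoalkylated isocyanide is deprotonated again, and its carbanion C1 closes the ring in a 7-exo-tet mode by displacing the leaving group at C7 (bromide, exchanged in the flask for iodide); aqueous acid then hydrates the isocyanide of 16, sulfinate leaves, and the N-formyl imine hydrolyses to the C1 ketone. The closest known reaction type is the double alkylation of tosylmethyl isocyanide with α,ω-dihalides followed by acid hydrolysis to cycloalkanones, which includes seven-membered ketones from bis(bromomethyl)biaryls. No lasting stereocentre is formed, since C1 of 16 becomes the carbonyl carbon, and C5 and C6 are untouched because the only carbon acids deprotonated by the limited amount of base are the two isocyanide C–H positions. The step needs ring closure to beat oligomerisation, and SN2 to beat SN2′ and elimination. The Z C3=C4 alkene and the vicinal aryl groups hold C2 and C7 close, slow addition keeps the open-chain anion dilute, the carbanion is soft and weakly basic, and both electrophilic carbons are primary. Because the carbonyl carbon is itself the linchpin, the ketone can only end up between C2 and C7.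

Step 10
Reactants: 17 (5S,6S)-6-(3,4-dimethoxyphenyl)-5-(3,5-dimethoxyphenyl)-3-[(E)-2-phenylethenyl]cyclohept-3-en-1-one
Product: 18 (5S,6S)-6-(3,4-dimethoxyphenyl)-5-(3,5-dimethoxyphenyl)-3-[(E)-2-phenylethenyl]cyclohept-2-en-1-one
Conditions: DBU (0.5 equiv), CH2Cl2, rt
Reagents that add atoms: none
Why: Base-catalysed 1,3-prototropic shift through the extended dienolate (deprotonation at C2, reprotonation at C4), which should move the ring alkene to C2=C3 where it is conjugated with both the ketone and the styryl group, while C5 and C6 carry no hydrogen that DBU can remove; any unconverted 17 is separated and resubmitted.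

Step 11
Reactants: 18 (5S,6S)-6-(3,4-dimethoxyphenyl)-5-(3,5-dimethoxyphenyl)-3-[(E)-2-phenylethenyl]cyclohept-2-en-1-one
Product: 19 (5S,6S)-6-(3,4-dihydroxyphenyl)-5-(3,5-dihydroxyphenyl)-3-[(E)-2-phenylethenyl]cyclohept-2-en-1-one
Conditions: BBr3 (8 equiv), CH2Cl2, −78 to 0 °C; then MeOH, aq. NaHCO3
Reagents that add atoms: none
Why: Lewis-acid cleavage of aryl methyl ethers, in which BBr3 coordinates each ether oxygen and bromide removes the methyl group by SN2, run cold so that conjugate addition of bromide to the dienone stays reversible and the stereocentres, which bear no heteroatom, are not touched.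

Compound list
1 | (3,4-dimethoxyphenyl)acetaldehyde | COc1ccc(CC=O)cc1OC | starting material
2 | (E)-1,3-dimethoxy-5-(2-nitroethenyl)benzene | COc1cc(/C=C/[N+](=O)[O-])cc(OC)c1 | starting material
3 | (2S,3S)-2-(3,4-dimethoxyphenyl)-3-(3,5-dimethoxyphenyl)-4-nitrobutanal | [O-][N+](=O)C[C@H](c1cc(OC)cc(OC)c1)[C@@H](c1ccc(OC)c(OC)c1)C=O | intermediate
4 | (2S,3S)-2-(3,4-dimethoxyphenyl)-3-(3,5-dimethoxyphenyl)-4-nitrobutan-1-ol | [O-][N+](=O)C[C@H](c1cc(OC)cc(OC)c1)[C@@H](c1ccc(OC)c(OC)c1)CO | intermediate
5 | (2S,3S)-2-(3,4-dimethoxyphenyl)-3-(3,5-dimethoxyphenyl)-4-nitrobutyl 2,2-dimethylpropanoate | [O-][N+](=O)C[C@H](c1cc(OC)cc(OC)c1)[C@@H](c1ccc(OC)c(OC)c1)COC(=O)C(C)(C)C | intermediate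
6 | (2S,3S)-2-(3,4-dimethoxyphenyl)-3-(3,5-dimethoxyphenyl)-4-oxobutyl 2,2-dimethylpropanoate | O=C[C@H](c1cc(OC)cc(OC)c1)[C@@H](c1ccc(OC)c(OC)c1)COC(=O)C(C)(C)C | intermediate
7 | methyl 2-[bis(2,2,2-trifluoroethoxy)phosphoryl]acetate | COC(=O)CP(=O)(OCC(F)(F)F)OCC(F)(F)F | starting material
8 | methyl 2-[bis(2,2,2-trifluoroethoxy)phosphoryl]-2,2-dibromoacetate | COC(=O)C(Br)(Br)P(=O)(OCC(F)(F)F)OCC(F)(F)F | intermediate
9 | methyl 2-[bis(2,2,2-trifluoroethoxy)phosphoryl]-2-bromoacetate (racemic) | COC(=O)C(Br)P(=O)(OCC(F)(F)F)OCC(F)(F)F | intermediate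
10 | methyl (2E,4R,5S)-2-bromo-5-(3,4-dimethoxyphenyl)-4-(3,5-dimethoxyphenyl)-6-[(2,2-dimethylpropanoyl)oxy]hex-2-enoate (ester cis to ring C5; the R descriptor is a priority effect of bromine, the spatial arrangement is unchanged) | COC(=O)/C(Br)=C\[C@H](c1cc(OC)cc(OC)c1)[C@@H](c1ccc(OC)c(OC)c1)COC(=O)C(C)(C)C | intermediate
11 | (2E,4R,5S)-2-bromo-5-(3,4-dimethoxyphenyl)-4-(3,5-dimethoxyphenyl)hex-2-ene-1,6-diol | OC/C(Br)=C\[C@H](c1cc(OC)cc(OC)c1)[C@@H](c1ccc(OC)c(OC)c1)CO | intermediate
12 | [(E)-2-phenylethenyl]boronic acid | OB(O)/C=C/c1ccccc1 | starting material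
13 | (2Z,4S,5S)-5-(3,4-dimethoxyphenyl)-4-(3,5-dimethoxyphenyl)-2-[(E)-2-phenylethenyl]hex-2-ene-1,6-diol | OC/C(/C=C/c1ccccc1)=C\[C@H](c1cc(OC)cc(OC)c1)[C@@H](c1ccc(OC)c(OC)c1)CO | intermediate
14 | [(1E,3Z,5S,6S)-7-bromo-3-(bromomethyl)-6-(3,4-dimethoxyphenyl)-5-(3,5-dimethoxyphenyl)hepta-1,3-dien-1-yl]benzene (bromomethyl cis to C5) | BrC/C(/C=C/c1ccccc1)=C\[C@H](c1cc(OC)cc(OC)c1)[C@@H](c1ccc(OC)c(OC)c1)CBr | intermediate
15 | tosylmethyl isocyanide | Cc1ccc(S(=O)(=O)C[N+]#[C-])cc1 | starting material
16 | (5S,6S)-6-(3,4-dimethoxyphenyl)-5-(3,5-dimethoxyphenyl)-1-isocyano-1-[(4-methylphenyl)sulfonyl]-3-[(E)-2-phenylethenyl]cyclohept-3-ene (both C1 epimers) | [C-]#[N+]C1(S(=O)(=O)c2ccc(C)cc2)CC(/C=C/c2ccccc2)=C[C@H](c2cc(OC)cc(OC)c2)[C@@H](c2ccc(OC)c(OC)c2)C1 | intermediate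
17 | (5S,6S)-6-(3,4-dimethoxyphenyl)-5-(3,5-dimethoxyphenyl)-3-[(E)-2-phenylethenyl]cyclohept-3-en-1-one | O=C1CC(/C=C/c2ccccc2)=C[C@H](c2cc(OC)cc(OC)c2)[C@@H](c2ccc(OC)c(OC)c2)C1 | intermediate
18 | (5S,6S)-6-(3,4-dimethoxyphenyl)-5-(3,5-dimethoxyphenyl)-3-[(E)-2-phenylethenyl]cyclohept-2-en-1-one | O=C1C=C(/C=C/c2ccccc2)C[C@H](c2cc(OC)cc(OC)c2)[C@@H](c2ccc(OC)c(OC)c2)C1 | intermediate
19 | (5S,6S)-6-(3,4-dihydroxyphenyl)-5-(3,5-dihydroxyphenyl)-3-[(E)-2-phenylethenyl]cyclohept-2-en-1-one (CNP0400050.1) | O=C1C=C(/C=C/c2ccccc2)C[C@H](c2cc(O)cc(O)c2)[C@@H](c2ccc(O)c(O)c2)C1 | target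

Total step count: 11. Longest linear sequence: 10 (steps 1–3 and 5–11; step 4 prepares the olefination reagent).

Steps most likely to fail

Step 9. The second alkylation forms a seven-membered ring and may be too slow, so that intermolecular alkylation (oligomers) or base-induced loss of HBr or sulfinate takes over. The fallback replaces the one-flask isocyanide linchpin by a stepwise sulfone linchpin; it sets out from 14 and comes back at 17. The sodium salt of methylthiomethyl p-tolyl sulfone (NaH, DMF, 0 °C) should alkylate 14 only at the allylic bromide and give the monoalkylated sulfone F1. F1 is then added slowly to NaH and NaI in DMF at 50 °C, where its carbanion should close the ring to the 1-(methylsulfanyl)-1-tosylcycloheptene F2. Hydrolysis of this thioacetal S,S-dioxide with aq. HCl in MeOH releases 17; any 18 formed alongside is simply carried on.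

Step 1. The α-aryl aldehyde 3 may epimerise at C6 through its enamine before it is reduced, which would erode the threo selectivity. The fallback sets C6 at a carbon that cannot epimerise and C5 under thermodynamic control. It replaces 1 and 2 by commercial furan-2(5H)-one and (3,4-dimethoxyphenyl)boronic acid, so it sets out from no numbered compound, and it comes back at 6. Rhodium-catalysed asymmetric 1,4-addition (Rh(acac)(C2H4)2, (S)-BINAP, dioxane/H2O, 100 °C) should give the (S)-β-aryl lactone F3, the sense being assigned by analogy with cyclic enones. Palladium-catalysed α-arylation of its zinc enolate with 1-bromo-3,5-dimethoxybenzene (LiN(SiMe3)2, ZnCl2, Pd(dba)2, P(t-Bu)3, THF), followed by DBU equilibration, should give the trans-diaryl lactone F4. Ring opening with Me2AlCl and MeNHOMe·HCl gives the hydroxy Weinreb amide F5, pivaloylation gives its pivalate F6, and i-Bu2AlH at −78 °C reduces the amide to 6.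

Step 5. The hindered aldehyde may react slowly enough for enolisation to scramble C5, or the geometric control may fall short. The fallback builds the alkene under neutral conditions and sets its geometry by site-selective cross-coupling; it sets out from 6 and comes back at 13. CBr4 and PPh3 (CH2Cl2, 0 °C) convert 6 into the 1,1-dibromoalkene F7. Coupling with 12 (Pd2(dba)3, tri(2-furyl)phosphine, aq. Na2CO3, dioxane, 65 °C) should replace only the less hindered bromine trans to C5 and give the (Z)-2-bromodiene F8. Stille coupling with Bu3SnCH2OH (Pd(PPh3)4, dioxane, 90 °C) gives the dienol pivalate F9, and i-Bu2AlH removes the pivalate to give 13.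

Further compounds
F1 | step 9 | 1-{[(3E,5S,6S)-7-bromo-6-(3,4-dimethoxyphenyl)-5-(3,5-dimethoxyphenyl)-1-(methylsulfanyl)-3-[(E)-2-phenylethenyl]hept-3-en-1-yl]sulfonyl}-4-methylbenzene (C1 epimers; C2 cis to C5 as in 14) | CSC(C/C(/C=C/c1ccccc1)=C\[C@H](c1cc(OC)cc(OC)c1)[C@@H](c1ccc(OC)c(OC)c1)CBr)S(=O)(=O)c1ccc(C)cc1
F2 | step 9 | (5S,6S)-6-(3,4-dimethoxyphenyl)-5-(3,5-dimethoxyphenyl)-1-(methylsulfanyl)-1-[(4-methylphenyl)sulfonyl]-3-[(E)-2-phenylethenyl]cyclohept-3-ene (C1 epimers) | CSC1(S(=O)(=O)c2ccc(C)cc2)CC(/C=C/c2ccccc2)=C[C@H](c2cc(OC)cc(OC)c2)[C@@H](c2ccc(OC)c(OC)c2)C1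
F3 | step 1 | (S)-4-(3,4-dimethoxyphenyl)oxolan-2-one | O=C1C[C@@H](c2ccc(OC)c(OC)c2)CO1
F4 | step 1 | (3S,4S)-4-(3,4-dimethoxyphenyl)-3-(3,5-dimethoxyphenyl)oxolan-2-one | O=C1[C@H](c2cc(OC)cc(OC)c2)[C@@H](c2ccc(OC)c(OC)c2)CO1
F5 | step 1 | (2S,3S)-3-(3,4-dimethoxyphenyl)-2-(3,5-dimethoxyphenyl)-4-hydroxy-N-methoxy-N-methylbutanamide | CON(C)C(=O)[C@H](c1cc(OC)cc(OC)c1)[C@@H](c1ccc(OC)c(OC)c1)CO
F6 | step 1 | (2S,3S)-2-(3,4-dimethoxyphenyl)-3-(3,5-dimethoxyphenyl)-4-[methoxy(methyl)amino]-4-oxobutyl 2,2-dimethylpropanoate | CON(C)C(=O)[C@H](c1cc(OC)cc(OC)c1)[C@@H](c1ccc(OC)c(OC)c1)COC(=O)C(C)(C)C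
F7 | step 5 | (2S,3R)-5,5-dibromo-2-(3,4-dimethoxyphenyl)-3-(3,5-dimethoxyphenyl)pent-4-en-1-yl 2,2-dimethylpropanoate | BrC(Br)=C[C@H](c1cc(OC)cc(OC)c1)[C@@H](c1ccc(OC)c(OC)c1)COC(=O)C(C)(C)C
F8 | step 5 | (2S,3R,4Z,6E)-5-bromo-2-(3,4-dimethoxyphenyl)-3-(3,5-dimethoxyphenyl)-7-phenylhepta-4,6-dien-1-yl 2,2-dimethylpropanoate | Br/C(/C=C/c1ccccc1)=C\[C@H](c1cc(OC)cc(OC)c1)[C@@H](c1ccc(OC)c(OC)c1)COC(=O)C(C)(C)C
F9 | step 5 | (2S,3S,4Z,6E)-2-(3,4-dimethoxyphenyl)-3-(3,5-dimethoxyphenyl)-5-(hydroxymethyl)-7-phenylhepta-4,6-dien-1-yl 2,2-dimethylpropanoate | OC/C(/C=C/c1ccccc1)=C\[C@H](c1cc(OC)cc(OC)c1)[C@@H](c1ccc(OC)c(OC)c1)COC(=O)C(C)(C)C
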